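**Retrosynthetic overview**

1. The target comes from its nona-O-benzyl ether 12 by a final global hydrogenolysis. The lower flavanonol unit (rings A'', B'', C'' with C2'' and C3'') is taken intact from (+)-taxifolin.
2. Ring C of the upper flavanone (O1, C2, C3, C4, C4a, C8a) comes from the five-membered oxygen ring of the benzofuran-3(2H)-one 10. A radical 1,2-acyl shift (ring expansion of the Dowd–Beckwith type) moves the C4 acyl carbon from C2 onto the exocyclic carbon that becomes C3.
3. The C3–C8'' bond comes from a thionium Friedel–Crafts alkylation of per-benzylated taxifolin 8 at C8'' by sulfide 5. The quaternary C2 of 5 comes from an asymmetric phase-transfer alkylation, and the 2-aryl ketone 4 from α-arylation of coumaranone 2.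
4. Enabling feature: in ring C of the upper unit the C4 ketone sits between C3, which is benzylic to ring A'' (C8''), and C2, which carries both O1 and ring B. A radical on the future C3 of the ring-contracted precursor can therefore take over the acyl group and end as an α-oxy, benzylic radical at C2.
5. Order of ring formation: rings A''/B''/C'' (chiral pool); ring A with its five-membered oxygen ring (commercial); ring B attached in step 2; ring C formed last, in step 7.

Key step: step 7

Assumption: the S configuration of 5 is chosen on an exo model for the acyl shift in step 7 (see there); if the sense of the catalyst in step 3 or of the relay proved opposite, the pseudoenantiomeric cinchona salt would give the antipode of 5 with no other change.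

**Route**

Step 1
Reactants: 1 4,6-dihydroxybenzofuran-3(2H)-one
Product: 2 4,6-bis(benzyloxy)benzofuran-3(2H)-one
Conditions: BnBr (2.2 equiv), K2CO3, DMF, 60 °C
Reagents that add atoms: benzyl bromide, BrCc1ccccc1
Why: Williamson ether synthesis: both phenoxides (the hydrogen-bonded 4-OH included at 60 °C) are O-benzylated while the less nucleophilic C2 methylene should stay untouched; no stereocentre is formed.

Step 2
Reactants: 2 4,6-bis(benzyloxy)benzofuran-3(2H)-one; 3 1,2-bis(benzyloxy)-4-bromobenzene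
Product: 4 (±)-4,6-bis(benzyloxy)-2-[3,4-bis(benzyloxy)phenyl]benzofuran-3(2H)-one
Conditions: Pd(OAc)2 (5 mol %), XPhos, K3PO4, PhMe, 100 °C, argon
Reagents that add atoms: none
Why: Palladium-catalysed α-arylation of a ketone (Buchwald–Hartwig type): oxidative addition of 3 to zerovalent palladium, enolate binding and reductive elimination form the C2–aryl bond, the more acidic product rests as its enolate and so resists a second arylation, and the new C2 centre is racemic and enolisable until it is fixed in step 3.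

Step 3
Reactants: 4 (±)-4,6-bis(benzyloxy)-2-[3,4-bis(benzyloxy)phenyl]benzofuran-3(2H)-one
Product: 5 (S)-4,6-bis(benzyloxy)-2-[3,4-bis(benzyloxy)phenyl]-2-[(phenylsulfanyl)methyl]benzofuran-3(2H)-one
Conditions: ClCH2SPh (1.2 equiv), N-[4-(trifluoromethyl)benzyl]cinchoninium bromide (10 mol %), 50% aq KOH, PhMe, −20 °C
Reagents that add atoms: chloromethyl phenyl sulfide, ClCSc1ccccc1
Why: Asymmetric phase-transfer alkylation: the chiral cinchona ammonium cation ion-pairs with the planar 3-oxidobenzofuran enolate and shields one face, so that C-alkylation by the soft α-thio chloride should set the quaternary C2 centre as S, in close analogy to cinchoninium-catalysed alkylations of 2-aryl-1-indanones.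

Step 4
Reactants: 6 (+)-taxifolin, (2R,3R)-2-(3,4-dihydroxyphenyl)-3,5,7-trihydroxychroman-4-one
Product: 7 (2R,3R)-5,7-bis(benzyloxy)-2-[3,4-bis(benzyloxy)phenyl]-3-hydroxychroman-4-one
Conditions: BnBr (4.5 equiv), K2CO3, DMF, 50 °C, argon
Reagents that add atoms: benzyl bromide, BrCc1ccccc1
Why: Williamson ether synthesis on the four phenols, run under argon at moderate temperature so that the base-sensitive trans stereocentres C2 and C3 (from the chiral pool) and the secondary 3-OH should stay untouched.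

Step 5
Reactants: 7 (2R,3R)-5,7-bis(benzyloxy)-2-[3,4-bis(benzyloxy)phenyl]-3-hydroxychroman-4-one
Product: 8 (2R,3R)-3,5,7-tris(benzyloxy)-2-[3,4-bis(benzyloxy)phenyl]chroman-4-one
Conditions: BnOC(=NH)CCl3 (1.5 equiv), TfOH (cat.), CH2Cl2–cyclohexane, 0 °C to rt
Reagents that add atoms: benzyl 2,2,2-trichloroacetimidate, N=C(OCc1ccccc1)C(Cl)(Cl)Cl
Why: Acid-catalysed O-benzylation with the trichloroacetimidate (SN1-type benzyl transfer) protects the 3-OH without the strong base that would epimerise or ring-open the flavanonol; no stereocentre is affected.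

Step 6
Reactants: 5 (S)-4,6-bis(benzyloxy)-2-[3,4-bis(benzyloxy)phenyl]-2-[(phenylsulfanyl)methyl]benzofuran-3(2H)-one; 8 (2R,3R)-3,5,7-tris(benzyloxy)-2-[3,4-bis(benzyloxy)phenyl]chroman-4-one
Product: 10 (2S)-4,6-bis(benzyloxy)-2-[3,4-bis(benzyloxy)phenyl]-2-{(phenylsulfanyl)[(2R,3R)-3,5,7-tris(benzyloxy)-2-(3,4-bis(benzyloxy)phenyl)-4-oxochroman-8-yl]methyl}benzofuran-3(2H)-one (both epimers at the sulfur-bearing carbon), via chloro sulfide 9 (not isolated)
Conditions: NCS (1.05 equiv), CH2Cl2, 0 °C; then 8 (1.1 equiv), ZnBr2, −40 to 0 °C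
Reagents that add atoms: none
Why: Pummerer-type α-chlorination of the sulfide followed by Friedel–Crafts alkylation through the thionium ion: ring A of 8 should attack with C8, which lies between one benzyloxy group and the ring oxygen and is less hindered than C6 between two benzyloxy groups, while the quaternary C2 of 5 cannot epimerise and the new sulfur-bearing stereocentre need not be controlled because it becomes a planar radical in step 7.

Step 7
Reactants: 10 the sulfide from step 6 (both epimers)
Product: 12 (2R,3S)-5,7-bis(benzyloxy)-2-[3,4-bis(benzyloxy)phenyl]-3-[(2R,3R)-3,5,7-tris(benzyloxy)-2-(3,4-bis(benzyloxy)phenyl)-4-oxochroman-8-yl]chroman-4-one (2,3-trans; nona-O-benzylmanniflavanone), via cis ketone 11 (not isolated)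
Conditions: Bu3SnH (1.5 equiv, syringe pump), AIBN (0.2 equiv), PhMe (high dilution), 110 °C; then TsOH (cat.), CH2Cl2, rt
Reagents that add atoms: none
Why: Proposed new method: the tributylstannyl radical cleaves the benzylic C–S bond, the exocyclic benzylic radical adds 3-exo-trig to the ring ketone, and β-scission of the former C2–C3 bond of the fused cyclopropyloxy radical gives the ring-expanded 4-oxochroman-2-yl radical, stabilised by O1 and ring B and quenched by the stannane; the closest known reaction type is the Dowd–Beckwith ring expansion of α-(halomethyl) cyclic β-keto esters, whose ester is replaced here by the α-oxygen and aryl group at C2. The six-membered ring C is therefore not closed by cyclisation onto a new atom but arises from the five-membered ring by 3-exo-trig closure and fragmentation, a net 1,2-shift of the acyl carbon from C2 to the exocyclic carbon. The configuration at C3 is relayed from the S quaternary centre of 10: in the late, cyclopropane-like transition state the bulky aryl group of the lower unit should point away from the benzofuranone bicycle (exo), which gives the 3R radical. Hydrogen should then be delivered to C2 anti to that aryl group, giving the 2,3-cis ketone 11 with C2 as R, and acid-catalysed enolisation inverts only the enolisable C3 to the diequatorial 2,3-trans isomer 12, while C2 has no enolisation pathway under acid and is kept. The step needs the acyl shift to outrun direct reduction of the first radical, 1,2-aryl migration and loss of the aryloxy radical by C2–O1 scission; slow addition of the stannane, the general preference of β-keto radicals for acyl over aryl shift, and the gain from a secondary benzylic to a tertiary α-oxy benzylic radical should secure this.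

Step 8
Reactants: 12 nona-O-benzylmanniflavanone
Product: 13 manniflavanone
Conditions: H2 (1 atm), Pd(OH)2/C, THF–MeOH, rt
Reagents that add atoms: none
Why: Catalytic hydrogenolysis of the nine benzyl ethers under neutral conditions at room temperature, where the aryl ketones, the cyclic benzylic C2–O1 bonds and all four stereocentres should persist.

**Compound list**

1 | 4,6-dihydroxybenzofuran-3(2H)-one | O=C1COc2cc(O)cc(O)c12 | starting material
2 | 4,6-bis(benzyloxy)benzofuran-3(2H)-one | O=C1COc2cc(OCc3ccccc3)cc(OCc3ccccc3)c12 | intermediate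
3 | 1,2-bis(benzyloxy)-4-bromobenzene | Brc1ccc(OCc2ccccc2)c(OCc2ccccc2)c1 | starting material
4 | (±)-4,6-bis(benzyloxy)-2-[3,4-bis(benzyloxy)phenyl]benzofuran-3(2H)-one | O=C1C(c2ccc(OCc3ccccc3)c(OCc3ccccc3)c2)Oc2cc(OCc3ccccc3)cc(OCc3ccccc3)c12 | intermediate
5 | (S)-4,6-bis(benzyloxy)-2-[3,4-bis(benzyloxy)phenyl]-2-[(phenylsulfanyl)methyl]benzofuran-3(2H)-one | O=C1[C@](CSc2ccccc2)(c2ccc(OCc3ccccc3)c(OCc3ccccc3)c2)Oc2cc(OCc3ccccc3)cc(OCc3ccccc3)c12 | intermediate
6 | (+)-taxifolin, (2R,3R)-2-(3,4-dihydroxyphenyl)-3,5,7-trihydroxychroman-4-one | O=C1c2c(O)cc(O)cc2O[C@H](c2ccc(O)c(O)c2)[C@H]1O | starting material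
7 | (2R,3R)-5,7-bis(benzyloxy)-2-[3,4-bis(benzyloxy)phenyl]-3-hydroxychroman-4-one | O=C1c2c(OCc3ccccc3)cc(OCc3ccccc3)cc2O[C@H](c2ccc(OCc3ccccc3)c(OCc3ccccc3)c2)[C@H]1O | intermediate
8 | (2R,3R)-3,5,7-tris(benzyloxy)-2-[3,4-bis(benzyloxy)phenyl]chroman-4-one | O=C1c2c(OCc3ccccc3)cc(OCc3ccccc3)cc2O[C@H](c2ccc(OCc3ccccc3)c(OCc3ccccc3)c2)[C@H]1OCc1ccccc1 | intermediate
9 | (2S)-4,6-bis(benzyloxy)-2-[3,4-bis(benzyloxy)phenyl]-2-[chloro(phenylsulfanyl)methyl]benzofuran-3(2H)-one (both epimers at the chlorinated carbon) | O=C1[C@](C(Cl)Sc2ccccc2)(c2ccc(OCc3ccccc3)c(OCc3ccccc3)c2)Oc2cc(OCc3ccccc3)cc(OCc3ccccc3)c12 | intermediate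
10 | (2S)-4,6-bis(benzyloxy)-2-[3,4-bis(benzyloxy)phenyl]-2-{(phenylsulfanyl)[(2R,3R)-3,5,7-tris(benzyloxy)-2-(3,4-bis(benzyloxy)phenyl)-4-oxochroman-8-yl]methyl}benzofuran-3(2H)-one (both epimers at the sulfur-bearing carbon) | O=C1[C@](C(Sc2ccccc2)c2c(OCc3ccccc3)cc(OCc3ccccc3)c3c2O[C@H](c2ccc(OCc4ccccc4)c(OCc4ccccc4)c2)[C@@H](OCc2ccccc2)C3=O)(c2ccc(OCc3ccccc3)c(OCc3ccccc3)c2)Oc2cc(OCc3ccccc3)cc(OCc3ccccc3)c12 | intermediate
11 | (2R,3R)-5,7-bis(benzyloxy)-2-[3,4-bis(benzyloxy)phenyl]-3-[(2R,3R)-3,5,7-tris(benzyloxy)-2-(3,4-bis(benzyloxy)phenyl)-4-oxochroman-8-yl]chroman-4-one (2,3-cis) | O=C1c2c(OCc3ccccc3)cc(OCc3ccccc3)c([C@H]3C(=O)c4c(OCc5ccccc5)cc(OCc5ccccc5)cc4O[C@H]3c3ccc(OCc4ccccc4)c(OCc4ccccc4)c3)c2O[C@H](c2ccc(OCc3ccccc3)c(OCc3ccccc3)c2)[C@H]1OCc1ccccc1 | intermediate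
12 | (2R,3S)-5,7-bis(benzyloxy)-2-[3,4-bis(benzyloxy)phenyl]-3-[(2R,3R)-3,5,7-tris(benzyloxy)-2-(3,4-bis(benzyloxy)phenyl)-4-oxochroman-8-yl]chroman-4-one (2,3-trans; nona-O-benzylmanniflavanone) | O=C1c2c(OCc3ccccc3)cc(OCc3ccccc3)c([C@@H]3C(=O)c4c(OCc5ccccc5)cc(OCc5ccccc5)cc4O[C@H]3c3ccc(OCc4ccccc4)c(OCc4ccccc4)c3)c2O[C@H](c2ccc(OCc3ccccc3)c(OCc3ccccc3)c2)[C@H]1OCc1ccccc1 | intermediate
13 | manniflavanone, (2R,3S)-2-(3,4-dihydroxyphenyl)-3-[(2R,3R)-2-(3,4-dihydroxyphenyl)-3,5,7-trihydroxy-4-oxochroman-8-yl]-5,7-dihydroxychroman-4-one | O=C1c2c(O)cc(O)c([C@@H]3C(=O)c4c(O)cc(O)cc4O[C@H]3c3ccc(O)c(O)c3)c2O[C@H](c2ccc(O)c(O)c2)[C@H]1O | target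

**Step count and risks**

Total step count: 8. Longest linear sequence: 6 steps (steps 1, 2, 3, 6, 7, 8).

Steps most likely to fail:

1. Step 7 (proposed new method). The first benzylic radical may be reduced before the acyl shift, or may fragment by loss of the aryloxy radical. The 3-exo closure may also show poor facial selectivity, so that the C3 and thence the C2 configuration is not relayed. Fallback, setting out from 10 and returning at 12: the sulfide would be ionised with AgOTf in the presence of solid NaHCO3 in CH2Cl2. The benzylic cation should undergo the acid-induced 1,2-acyl shift known from the conversion of chalcone epoxides into isoflavone precursors and lose the C3 proton. This gives the 3-aryl flavone (2R,3R)-3,5,7-tris(benzyloxy)-2-[3,4-bis(benzyloxy)phenyl]-8-{5,7-bis(benzyloxy)-2-[3,4-bis(benzyloxy)phenyl]-4-oxo-4H-chromen-3-yl}chroman-4-one F1. Conjugate reduction of its C2=C3 bond would follow, either with copper hydride generated from Cu(OAc)2, a DTBM-SEGPHOS antipode and a silane, or with LiBH(s-Bu)3 and chromatographic removal of the C2 epimer. Protonation of the enolate to the trans ketone leads back to 12, so that C2 is set by the reducing agent and no longer by the radical relay.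

2. Step 6. Regiochemical leakage to C6 of 8 may occur, and the product sulfide may re-ionise under the Lewis acid and undergo a premature cationic acyl shift. Fallback, setting out from 6 and returning at 12: benzylation of only the 7-, 3'- and 4'-phenols (BnBr 3 equiv, K2CO3, rt) would give (2R,3R)-7-(benzyloxy)-2-[3,4-bis(benzyloxy)phenyl]-3,5-dihydroxychroman-4-one F2. Bromination ortho to the free, hydrogen-bonded 5-OH (NBS, CH2Cl2, 0 °C) would give the 6-bromide (2R,3R)-7-(benzyloxy)-2-[3,4-bis(benzyloxy)phenyl]-6-bromo-3,5-dihydroxychroman-4-one F3. Benzylation of the 5-OH and 3-OH (BnBr, Ag2O, DMF) would give (2R,3R)-3,5,7-tris(benzyloxy)-2-[3,4-bis(benzyloxy)phenyl]-6-bromochroman-4-one F4, in which C6 is blocked. Alkylation by chloro sulfide 9 under the conditions of step 6 can then occur only at C8 and would give the 6-bromo analogue of 10 F5. Under the conditions of step 7 with one more equivalent of Bu3SnH the aryl bromide is reduced as well, so the sequence rejoins the route at 12.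

3. Step 3. O-alkylation of the ambident enolate may compete, and facial discrimination by the ammonium ion pair may be insufficient. Fallback, setting out from 4 and returning at 10: an organocatalytic asymmetric hydroxymethylation of 4 (paraformaldehyde, cinchona-derived bifunctional squaramide, PhMe) would give (R)-4,6-bis(benzyloxy)-2-[3,4-bis(benzyloxy)phenyl]-2-(hydroxymethyl)benzofuran-3(2H)-one F6. This has the same spatial arrangement at C2 as 5. Dess–Martin oxidation would give the aldehyde (R)-4,6-bis(benzyloxy)-2-[3,4-bis(benzyloxy)phenyl]-3-oxo-2,3-dihydrobenzofuran-2-carbaldehyde F7. Condensation of F7 with PhSH and 8 under BF3·OEt2 (hemithioacetal, thionium ion, Friedel–Crafts alkylation at C8) would deliver 10 directly.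

**Further compounds**

F1 | step 7 | (2R,3R)-3,5,7-tris(benzyloxy)-2-[3,4-bis(benzyloxy)phenyl]-8-{5,7-bis(benzyloxy)-2-[3,4-bis(benzyloxy)phenyl]-4-oxo-4H-chromen-3-yl}chroman-4-one | O=C1c2c(OCc3ccccc3)cc(OCc3ccccc3)c(-c3c(-c4ccc(OCc5ccccc5)c(OCc5ccccc5)c4)oc4cc(OCc5ccccc5)cc(OCc5ccccc5)c4c3=O)c2O[C@H](c2ccc(OCc3ccccc3)c(OCc3ccccc3)c2)[C@H]1OCc1ccccc1
F2 | step 6 | (2R,3R)-7-(benzyloxy)-2-[3,4-bis(benzyloxy)phenyl]-3,5-dihydroxychroman-4-one | O=C1c2c(O)cc(OCc3ccccc3)cc2O[C@H](c2ccc(OCc3ccccc3)c(OCc3ccccc3)c2)[C@H]1O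
F3 | step 6 | (2R,3R)-7-(benzyloxy)-2-[3,4-bis(benzyloxy)phenyl]-6-bromo-3,5-dihydroxychroman-4-one | O=C1c2c(O)c(Br)c(OCc3ccccc3)cc2O[C@H](c2ccc(OCc3ccccc3)c(OCc3ccccc3)c2)[C@H]1O
F4 | step 6 | (2R,3R)-3,5,7-tris(benzyloxy)-2-[3,4-bis(benzyloxy)phenyl]-6-bromochroman-4-one | O=C1c2c(OCc3ccccc3)c(Br)c(OCc3ccccc3)cc2O[C@H](c2ccc(OCc3ccccc3)c(OCc3ccccc3)c2)[C@H]1OCc1ccccc1
F5 | step 6 | (2S)-4,6-bis(benzyloxy)-2-[3,4-bis(benzyloxy)phenyl]-2-{(phenylsulfanyl)[(2R,3R)-3,5,7-tris(benzyloxy)-2-(3,4-bis(benzyloxy)phenyl)-6-bromo-4-oxochroman-8-yl]methyl}benzofuran-3(2H)-one (both epimers at the sulfur-bearing carbon) | O=C1[C@](C(Sc2ccccc2)c2c(OCc3ccccc3)c(Br)c(OCc3ccccc3)c3c2O[C@H](c2ccc(OCc4ccccc4)c(OCc4ccccc4)c2)[C@@H](OCc2ccccc2)C3=O)(c2ccc(OCc3ccccc3)c(OCc3ccccc3)c2)Oc2cc(OCc3ccccc3)cc(OCc3ccccc3)c12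
F6 | step 3 | (R)-4,6-bis(benzyloxy)-2-[3,4-bis(benzyloxy)phenyl]-2-(hydroxymethyl)benzofuran-3(2H)-one | O=C1[C@](CO)(c2ccc(OCc3ccccc3)c(OCc3ccccc3)c2)Oc2cc(OCc3ccccc3)cc(OCc3ccccc3)c12
F7 | step 3 | (R)-4,6-bis(benzyloxy)-2-[3,4-bis(benzyloxy)phenyl]-3-oxo-2,3-dihydrobenzofuran-2-carbaldehyde | O=C1[C@](C=O)(c2ccc(OCc3ccccc3)c(OCc3ccccc3)c2)Oc2cc(OCc3ccccc3)cc(OCc3ccccc3)c12
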